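**Plan**

1. The hydroxy quinone methide is traced back to the catechol dimethyl ether 28 (C7–H restored). Cutting the bond from the spiro carbon to the ring CH2 (C4′) re-expands the bicyclo[3.1.0]hexane to a norcarane and turns the 2-indanone into indene oxide 27.
2. Enabling feature: the spiro carbon bears aryl C14, the ketone carbon, a cyclopropane CH and a ring CH2. This is what a 1,2-shift of CH2 leaves when an epoxide on the C=C shared by the indane five-ring and a norcarene six-ring opens at its benzylic, cyclopropyl-flanked carbon.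
3. Indene 26 is cut at C7–C3′ (cation–olefin closure) and C14–C2′ (Suzuki coupling) into bromo ketone 23, made from carnosic acid, and alkenyl boronate 15.
4. Forward: side chain first (Michael addition), six-ring attached by allylboration, cyclopropane closed by enolate displacement, coupling, five-ring closure, epoxidation, six-to-five ring contraction, then unmasking and oxidation.
5. Stereochemistry: chain centre from organocatalysis; cyclopropane centres from reagent-controlled allylboration relayed by SN2 inversion; C5 and C10 from carnosic acid; spiro centre from epoxidation anti to the cyclopropane and stereospecific anti migration.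

Key step: step 20

Locants: abietane numbering for the diterpene (C7 benzylic, C14 the free aromatic position); primed locants for the bicyclo[4.1.0]heptane (C1′/C6′ ring fusion, C7′ apex, C2′ carbonyl carbon, C3′ its CH2 neighbour, C4′ the next CH2).
Assumption 1: the absolute sense of steps 1 and 2 is assigned by the usual enamine-shielding and chair allylboration models; the antipodal catalyst or pinene would be used should either prove opposite.
Assumption 2: the carbinol centres of 11 and 25 are destroyed in the following step and are drawn as the isomers expected from addition anti to the ring substituent and from axial hydride delivery; rotamers of 24 and 25 about C14–C2′ converge in step 18.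

**Step 1**
Reactants: 1 isovaleraldehyde (3-methylbutanal); 2 methyl vinyl ketone (but-3-en-2-one)
Product: 3 (2S)-5-oxo-2-(propan-2-yl)hexanal
Conditions: (S)-2-[methoxy(diphenyl)methyl]pyrrolidine (5 mol %), ethyl 3,4-dihydroxybenzoate (20 mol %), neat, 4 °C
Reagents that add atoms: none
Why: Enamine-catalysed Michael addition of an aldehyde to an enone, in which the diarylmethyl group shields one face of the E-enamine so that the enone should add to the other and set the (S) α-centre; the aldehyde is used at once to avoid epimerisation.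

**Step 2**
Reactants: 3 (2S)-5-oxo-2-(propan-2-yl)hexanal; 4 cyclohexa-1,3-diene
Product: 7 (5S,6R)-6-[(1R)-cyclohex-2-en-1-yl]-6-hydroxy-5-(propan-2-yl)hexan-2-one, via cyclohexenylborane 5 (not isolated), via borinate ester 6 (not isolated)
Conditions: (−)-Ipc2BH [from (+)-α-pinene], 4, THF, −25 °C; 3, −78 °C; then NaBO3·4H2O, H2O, rt
Reagents that add atoms: none
Why: Asymmetric allylboration through a closed chair (Zimmerman–Traxler) transition state: the ring-locked Z-allylborane should add to the Si face of the aldehyde under control of the isopinocampheyl groups (overriding the α-centre and sparing the ketone) and, being Z, give only the syn relation between the carbinol and the ring stereocentre.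

**Step 3**
Reactants: 7 (5S,6R)-6-[(1R)-cyclohex-2-en-1-yl]-6-hydroxy-5-(propan-2-yl)hexan-2-one
Product: 8 (1R,2S)-1-[(1R)-cyclohex-2-en-1-yl]-5-oxo-2-(propan-2-yl)hexyl methanesulfonate
Conditions: MsCl, Et3N, CH2Cl2, 0 °C
Reagents that add atoms: methanesulfonyl chloride, CS(=O)(=O)Cl
Why: O-Sulfonylation via sulfene acylates even this hindered secondary alcohol at oxygen, so the carbinol configuration is kept and the future leaving group is installed.

**Step 4**
Reactants: 8 (1R,2S)-1-[(1R)-cyclohex-2-en-1-yl]-5-oxo-2-(propan-2-yl)hexyl methanesulfonate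
Product: 9 (1R,2S)-1-[(1R)-cyclohex-2-en-1-yl]-4-(2-methyl-1,3-dioxolan-2-yl)-2-(propan-2-yl)butyl methanesulfonate
Conditions: TMSOCH2CH2OTMS, TMSOTf (5 mol %), CH2Cl2, −78 to −20 °C
Reagents that add atoms: 1,2-bis(trimethylsilyloxy)ethane, C[Si](C)(C)OCCO[Si](C)(C)C
Why: Aprotic silyl-transfer ketalisation masks the methyl ketone (needed for the borane, base and hydride steps) at a temperature at which the homoallylic mesylate does not ionise.

**Step 5**
Reactants: 9 (1R,2S)-1-[(1R)-cyclohex-2-en-1-yl]-4-(2-methyl-1,3-dioxolan-2-yl)-2-(propan-2-yl)butyl methanesulfonate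
Product: 11 trans-3-hydroxycyclohexyl mesylate (OH on the ring carbon meta to the side chain; other centres as in 9), via alkylborane 10 (not isolated)
Conditions: 9-BBN (2 equiv), THF, rt to 45 °C; then NaBO3·4H2O, H2O, rt
Reagents that add atoms: sodium perborate, [Na+].[Na+].O[B-]1(O)OO[B-](O)(O)OO1
Why: Hydroboration–oxidation in which the bulky borane places boron on the alkene carbon remote from the branched allylic substituent and anti to it; only the regiochemistry matters because the new carbinol is oxidised next.

**Step 6**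
Reactants: 11 trans-3-hydroxycyclohexyl mesylate
Product: 12 3-oxocyclohexyl mesylate (γ-mesyloxy ketone; other centres as in 9)
Conditions: TPAP (5 mol %), NMO, 4 Å MS, CH2Cl2, rt
Reagents that add atoms: none
Why: Ley–Griffith oxidation converts the secondary alcohol to the ketone under neutral conditions that leave the mesylate and the ketal untouched.

**Step 7**
Reactants: 12 3-oxocyclohexyl mesylate
Product: 13 (1S,6S,7S)-7-[(3S)-4-methyl-1-(2-methyl-1,3-dioxolan-2-yl)pentan-3-yl]bicyclo[4.1.0]heptan-2-one (side chain exo)
Conditions: t-BuOK, t-BuOH/THF, 0 °C to rt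
Reagents that add atoms: none
Why: Intramolecular enolate alkylation (3-exo-tet γ-elimination, as in the classical carone synthesis): under equilibrating conditions the enolate on the substituted side displaces the mesylate with inversion, the ring fusion is necessarily cis, and the syn precursor places the chain exo.

**Step 8**
Reactants: 13 (1S,6S,7S)-7-substituted bicyclo[4.1.0]heptan-2-one
Product: 14 bicyclo[4.1.0]hept-2-en-2-yl trifluoromethanesulfonate (C2′=C3′ enol triflate of 13)
Conditions: KHMDS, THF, −78 °C; PhNTf2, −78 to 0 °C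
Reagents that add atoms: N-phenylbis(trifluoromethanesulfonimide), O=S(=O)(N(c1ccccc1)S(=O)(=O)C(F)(F)F)C(F)(F)F
Why: Enolate O-triflation is regiospecific because the only other α-carbon is the cyclopropane bridgehead, which cannot be enolised.

**Step 9**
Reactants: 14 enol triflate
Product: 15 pinacol alkenylboronate (Bpin on C2′ of the norcar-2-ene)
Conditions: B2pin2, PdCl2(dppf) (3 mol %), KOAc, dioxane, 80 °C
Reagents that add atoms: bis(pinacolato)diboron, CC1(C)OB(OC1(C)C)B1OC(C)(C)C(C)(C)O1
Why: Miyaura borylation of an alkenyl triflate retains the ring-fixed alkene and the cyclopropane, which has no low-energy thermal pathway at this temperature.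

**Step 10**
Reactants: 16 carnosic acid
Product: 17 methyl 11,12-di-O-methylcarnosate
Conditions: MeI (excess), K2CO3, DMF, 50 °C, argon
Reagents that add atoms: iodomethane, CI
Why: Williamson-type O-methylation of both phenols and the carboxylate under exclusion of air protects the oxidation-prone catechol as its robust dimethyl ether.

**Step 11**
Reactants: 17 methyl 11,12-di-O-methylcarnosate
Product: 18 11,12-dimethoxyabieta-8,11,13-trien-20-ol
Conditions: LiAlH4, THF, reflux
Reagents that add atoms: none
Why: Hydride reduction of the hindered angular ester to the neopentyl alcohol needs only forcing temperature and touches no stereocentre.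

**Step 12**
Reactants: 18 11,12-dimethoxyabieta-8,11,13-trien-20-ol
Product: 19 11,12-dimethoxyabieta-8,11,13-trien-20-al
Conditions: TPAP (5 mol %), NMO, 4 Å MS, CH2Cl2, rt
Reagents that add atoms: none
Why: Ley–Griffith oxidation stops at the non-enolisable aldehyde.

**Step 13**
Reactants: 19 11,12-dimethoxyabieta-8,11,13-trien-20-al
Product: 21 11,12-dimethoxyabieta-8,11,13-triene, via hydrazone 20 (not isolated)
Conditions: N2H4·H2O, KOH, diethylene glycol, 130 then 200 °C
Reagents that add atoms: none
Why: Wolff–Kishner reduction (Huang–Minlon procedure) turns the angular aldehyde into the C10 methyl group through a carbanion, avoiding the aryl-shift ring expansion that cationic or radical deoxygenation at C20 would invite.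

**Step 14**
Reactants: 21 11,12-dimethoxyabieta-8,11,13-triene
Product: 22 14-bromo-11,12-dimethoxyabieta-8,11,13-triene
Conditions: NBS, MeCN, 0 °C to rt, dark
Reagents that add atoms: N-bromosuccinimide, O=C1CCC(=O)N1Br
Why: Electrophilic aromatic bromination can only go to C14, the single free ring position, which is para to the C11 methoxy group; polar conditions suppress benzylic bromination.

**Step 15**
Reactants: 22 14-bromo-11,12-dimethoxyabieta-8,11,13-triene
Product: 23 14-bromo-11,12-dimethoxyabieta-8,11,13-trien-7-one
Conditions: CrO3, AcOH/Ac2O, 0 °C to rt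
Reagents that add atoms: chromium trioxide, O=[Cr](=O)=O
Why: Chromium(VI) benzylic oxidation is selective for the ring methylene C7, which is para-activated by the C12 methoxy group, as is usual in the abietatriene series.

**Step 16**
Reactants: 15 pinacol alkenylboronate; 23 14-bromo-11,12-dimethoxyabieta-8,11,13-trien-7-one
Product: 24 11,12-dimethoxy-7-oxoabieta-8,11,13-triene bearing the norcar-2-en-2-yl unit at C14 (C14–C2′ bond)
Conditions: Pd(OAc)2 (5 mol %), SPhos (10 mol %), K3PO4, toluene/H2O, 90 °C
Reagents that add atoms: none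
Why: Suzuki–Miyaura coupling with a bulky electron-rich biarylphosphine tolerates the di-ortho-substituted bromide, whose ortho carbonyl aids oxidative addition, and joins the fragments without touching any stereocentre.

**Step 17**
Reactants: 24 coupled aryl ketone
Product: 25 7β-alcohol of 24
Conditions: LiAlH4, THF, −20 to 0 °C
Reagents that add atoms: none
Why: Hydride reduction of the only unmasked carbonyl gives the benzylic alcohol that serves as cation precursor; its configuration is immaterial.

**Step 18**
Reactants: 25 7β-alcohol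
Product: 26 fused indene (C2′=C3′ shared by the indane five-ring and the norcarene six-ring; C7–H α; cyclopropane on the α-face; ketal side chain)
Conditions: Bi(OTf)3 (5 mol %), 4 Å MS, CH2Cl2, −20 to 0 °C
Reagents that add atoms: none
Why: Dehydrative cation–olefin cyclisation (Nazarov-type 4π closure of a benzylic pentadienyl cation): the C7 cation stabilised by the para C12 methoxy group is captured by C3′ of the ortho alkenyl group, the C2′ cation then loses H3′ to give the tetrasubstituted indene, and the conrotation that keeps ring B in its half-chair leaves C7–H α.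

**Step 19**
Reactants: 26 fused indene
Product: 27 indene oxide (oxygen on the β-face: anti to the cyclopropane, syn to C6)
Conditions: DMDO (1.2 equiv), acetone/CH2Cl2, −40 to −20 °C; cold evaporation in base-washed glassware, used crude
Reagents that add atoms: dimethyldioxirane, CC1(C)OO1
Why: Concerted dioxirane oxygen transfer under neutral conditions is expected on the β-face, because the endo hydrogen of the cyclopropane apex lies under C2′ on the α-face whereas C6 is splayed away from C3′ by the peri fusion; this sets both epoxide carbons with oxygen anti to the cyclopropane.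

**Step 20**
Reactants: 27 indene oxide
Product: 28 spiro 2-indanone (spiro carbon = C2 of the bicyclo[3.1.0]hexane; aryl cis and ketone trans to the cyclopropane; catechol dimethyl ether; ketal side chain)
Conditions: BF3·OEt2 (0.3 equiv), CH2Cl2, −78 °C; Et3N quench, then aq. NaHCO3
Reagents that add atoms: none
Why: BF3 binds the epoxide oxygen and the C2′–O bond ionises, since only C2′ is benzylic (para to the C11 methoxy group through C14) and flanked by the cyclopropane; the ring CH2 (C4′), which stands on C3′ anti to the oxygen and parallel to the vacant orbital, then shifts to C2′ while C3′–O becomes the carbonyl. This is a Meinwald (epoxide semipinacol) rearrangement of a tetrasubstituted aryl epoxide to an α-quaternary ketone. The five-membered ring of the bicyclo[3.1.0]hexane arises by contraction of the norcarane six-ring through this suprafacial 1,2-alkyl shift (a ring contraction, not an exo or endo cyclisation), and the indane becomes a 2-indanone. The spiro carbon is the one new stereocentre: C4′ enters C2′ on the face opposite the departing oxygen, so the β-epoxide places the aryl group cis and the ketone trans to the cyclopropane. The step needs migration of C4′ instead of benzylic C7, and a 1,2-shift instead of cyclopropane cleavage; C7 lies in the nodal plane of the cation within the flat five-ring and its shift would give a strained benzocyclobutene, while low temperature, sub-stoichiometric Lewis acid and a non-nucleophilic medium keep the cyclopropylcarbinyl cation from opening.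

**Step 21**
Reactants: 28 spiro 2-indanone
Product: 29 catechol diketone (11,12-diol; free methyl ketone)
Conditions: BBr3 (8 equiv), CH2Cl2, −78 to 0 °C; aq. NaHCO3, argon
Reagents that add atoms: water, O
Why: Boron tribromide cleaves both hindered aryl methyl ethers, as is standard for 11,12-dimethoxyabietanes, and opens the dioxolane, which the aqueous work-up hydrolyses to the methyl ketone; the non-conjugated cyclopropane and the ketones are not affected at this temperature.

**Step 22**
Reactants: 29 catechol diketone
Product: 31 CNP0140364.1, via ortho-quinone 30 (not isolated)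
Conditions: Ag2O (3 equiv), Et2O, rt; then brief contact with silica gel
Reagents that add atoms: none
Why: Catechol oxidation gives the 11,12-ortho-quinone, whose C7–H (α to the indanone carbonyl and vinylogous to the C11 carbonyl) tautomerises to the conjugated, hydrogen-bonded 11-hydroxy-12-oxo quinone methide, as in the taxodione series; the last stereocentre at C7 disappears.

**Compound list**

1 | isovaleraldehyde | CC(C)CC=O | starting material
2 | methyl vinyl ketone | CC(=O)C=C | starting material
3 | (2S)-5-oxo-2-(propan-2-yl)hexanal | CC(=O)CC[C@@H](C(C)C)C=O | intermediate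
4 | cyclohexa-1,3-diene | C1=CC=CCC1 | starting material
5 | B-[(1S)-cyclohex-2-en-1-yl]diisopinocampheylborane | B([C@@H]1C=CCCC1)([C@@H]1C[C@@H]2C[C@@H](C2(C)C)[C@H]1C)[C@@H]1C[C@@H]2C[C@@H](C2(C)C)[C@H]1C | intermediate (not isolated)
6 | diisopinocampheylborinate ester of 7 | CC(=O)CC[C@@H](C(C)C)[C@@H](OB([C@@H]2C[C@@H]3C[C@@H](C3(C)C)[C@H]2C)[C@@H]2C[C@@H]3C[C@@H](C3(C)C)[C@H]2C)[C@H]1C=CCCC1 | intermediate (not isolated)
7 | (5S,6R)-6-[(1R)-cyclohex-2-en-1-yl]-6-hydroxy-5-(propan-2-yl)hexan-2-one | CC(=O)CC[C@@H](C(C)C)[C@@H](O)[C@H]1C=CCCC1 | intermediate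
8 | (1R,2S)-1-[(1R)-cyclohex-2-en-1-yl]-5-oxo-2-(propan-2-yl)hexyl methanesulfonate | CC(=O)CC[C@@H](C(C)C)[C@@H](OS(C)(=O)=O)[C@H]1C=CCCC1 | intermediate
9 | (1R,2S)-1-[(1R)-cyclohex-2-en-1-yl]-4-(2-methyl-1,3-dioxolan-2-yl)-2-(propan-2-yl)butyl methanesulfonate | CC1(CC[C@@H](C(C)C)[C@@H](OS(C)(=O)=O)[C@H]2C=CCCC2)OCCO1 | intermediate
10 | B-alkyl-9-BBN adduct of 9 (boron trans-1,3 to the side chain) | CC1(CC[C@@H](C(C)C)[C@@H](OS(C)(=O)=O)[C@H]2C[C@H](B3C4CCCC3CCC4)CCC2)OCCO1 | intermediate (not isolated)
11 | trans-3-hydroxycyclohexyl mesylate | CC1(CC[C@@H](C(C)C)[C@@H](OS(C)(=O)=O)[C@H]2C[C@H](O)CCC2)OCCO1 | intermediate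
12 | 3-oxocyclohexyl mesylate | CC1(CC[C@@H](C(C)C)[C@@H](OS(C)(=O)=O)[C@H]2CC(=O)CCC2)OCCO1 | intermediate
13 | (1S,6S,7S)-7-[(3S)-4-methyl-1-(2-methyl-1,3-dioxolan-2-yl)pentan-3-yl]bicyclo[4.1.0]heptan-2-one | CC1(CC[C@@H](C(C)C)[C@H]2[C@@H]3CCCC(=O)[C@@H]32)OCCO1 | intermediate
14 | enol triflate of 13 | CC1(CC[C@@H](C(C)C)[C@H]2[C@@H]3CCC=C(OS(=O)(=O)C(F)(F)F)[C@@H]32)OCCO1 | intermediate
15 | pinacol alkenylboronate | CC1(CC[C@@H](C(C)C)[C@H]2[C@@H]3CCC=C(B4OC(C)(C)C(C)(C)O4)[C@@H]32)OCCO1 | intermediate
16 | carnosic acid | CC(C)c1cc2c(c(O)c1O)[C@@]1(C(=O)O)CCCC(C)(C)[C@@H]1CC2 | starting material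
17 | methyl 11,12-di-O-methylcarnosate | CC(C)c1cc2c(c(OC)c1OC)[C@@]1(C(=O)OC)CCCC(C)(C)[C@@H]1CC2 | intermediate
18 | 11,12-dimethoxyabieta-8,11,13-trien-20-ol | CC(C)c1cc2c(c(OC)c1OC)[C@@]1(CO)CCCC(C)(C)[C@@H]1CC2 | intermediate
19 | 11,12-dimethoxyabieta-8,11,13-trien-20-al | CC(C)c1cc2c(c(OC)c1OC)[C@@]1(C=O)CCCC(C)(C)[C@@H]1CC2 | intermediate
20 | hydrazone of 19 | CC(C)c1cc2c(c(OC)c1OC)[C@@]1(/C=N/N)CCCC(C)(C)[C@@H]1CC2 | intermediate (not isolated)
21 | 11,12-dimethoxyabieta-8,11,13-triene | CC(C)c1cc2c(c(OC)c1OC)[C@@]1(C)CCCC(C)(C)[C@@H]1CC2 | intermediate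
22 | 14-bromo-11,12-dimethoxyabieta-8,11,13-triene | CC(C)c1c(Br)c2c(c(OC)c1OC)[C@@]1(C)CCCC(C)(C)[C@@H]1CC2 | intermediate
23 | 14-bromo-11,12-dimethoxyabieta-8,11,13-trien-7-one | CC(C)c1c(Br)c2c(c(OC)c1OC)[C@@]1(C)CCCC(C)(C)[C@@H]1CC2=O | intermediate
24 | C14-(norcar-2-en-2-yl) 7-ketone | CC1(CC[C@@H](C(C)C)[C@H]2[C@@H]3CCC=C([C@@H]32)c2c(C(C)C)c(OC)c(OC)c3c2C(=O)C[C@H]2C(C)(C)CCC[C@]32C)OCCO1 | intermediate
25 | 7β-alcohol of 24 | CC1(CC[C@@H](C(C)C)[C@H]2[C@@H]3CCC=C([C@@H]32)c2c(C(C)C)c(OC)c(OC)c3c2[C@@H](O)C[C@H]2C(C)(C)CCC[C@]32C)OCCO1 | intermediate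
26 | fused indene (C7–H α) | CC1(CC[C@@H](C(C)C)[C@H]2[C@@H]3CCC4=C([C@@H]32)c2c(C(C)C)c(OC)c(OC)c3c2[C@@H]4C[C@H]2C(C)(C)CCC[C@]32C)OCCO1 | intermediate
27 | indene oxide (O anti to cyclopropane) | CC1(CC[C@@H](C(C)C)[C@H]2[C@@H]3CC[C@]4(O5)[C@H]6C[C@H]7C(C)(C)CCC[C@]7(C)c8c(OC)c(OC)c(C(C)C)c(c86)[C@]45[C@@H]32)OCCO1 | intermediate
28 | spiro 2-indanone, catechol dimethyl ether, ketal | CC1(CC[C@@H](C(C)C)[C@H]2[C@@H]3CC[C@@]4(C(=O)[C@@H]5c6c4c(C(C)C)c(OC)c(OC)c6[C@@]4(C)CCCC(C)(C)[C@@H]4C5)[C@@H]32)OCCO1 | intermediate
29 | catechol diketone | CC(=O)CC[C@@H](C(C)C)[C@H]1[C@@H]2CC[C@@]3(C(=O)[C@@H]4c5c3c(C(C)C)c(O)c(O)c5[C@@]3(C)CCCC(C)(C)[C@@H]3C4)[C@@H]21 | intermediate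
30 | 11,12-ortho-quinone | CC(=O)CC[C@@H](C(C)C)[C@H]1[C@@H]2CC[C@@]3(C(=O)[C@@H]4C5=C([C@@]6(C)CCCC(C)(C)[C@@H]6C4)C(=O)C(=O)C(C(C)C)=C53)[C@@H]21 | intermediate (not isolated)
31 | CNP0140364.1: 11-hydroxy-12-oxoabieta-7,9(11),13-triene quinone methide whose C7 and C14 are bridged by a ketone carbon and a spiro carbon that is C2 of an exo-6-[(3S)-2-methyl-6-oxoheptan-3-yl]bicyclo[3.1.0]hexane | CC(=O)CC[C@@H](C(C)C)[C@H]1[C@@H]2CC[C@@]3(C(=O)C4=C5C3=C(C(C)C)C(=O)C(O)=C5[C@@]3(C)CCCC(C)(C)[C@@H]3C4)[C@@H]21 | target

**Step count and risks**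

Total steps: 22 (9 to boronate 15, 6 to bromo ketone 23, 7 from their union to the target). Longest linear sequence: 16 steps (steps 1–9 and 16–22).

Steps most likely to fail:

Step 19. Oxygen transfer may show poor or reversed facial selectivity, since C6 screens one face of the tetrasubstituted alkene and the cyclopropane the other, and the product may open during isolation. The fallback sets out from 26 and comes back at 27. NBS in aqueous THF at 0 °C should place bromonium on the face the dioxirane prefers and water on benzylic C2′ from the opposite face, giving the bromohydrin F1. K2CO3 in MeOH then closes the oxirane with inversion at C3′. This two-step sequence puts the oxygen on the face opposite to the one a direct electrophile attacks, so it delivers 27 when direct epoxidation goes the wrong way.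

Step 20. The ionised epoxide may collapse before the shift, by capture with fluoride or adventitious water or by cleavage of the cyclopropane, or it may not survive handling at all. The fallback sets out from 26 and comes back at 28. Stoichiometric OsO4 with pyridine in CH2Cl2, followed by NaHSO3, should give the cis-diol F2 on the same face as the epoxide; it is stable, can be purified and has a configuration that can be checked. Anhydrous TsOH (catalytic) with MgSO4 in CH2Cl2 at 0 °C then ionises only the benzylic C2′ hydroxyl, and the remaining C3′ hydroxyl drives the same CH2 shift as a pinacol rearrangement.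

Step 18. The cationic closure may be diverted by cyclopropane cleavage at the C2′ cation, by loss of the ketal, or by a sluggish approach of the twisted alkenyl group to C7. The fallback closes the five-ring from the other side; it sets out from 21 and 13 and comes back at 26. CrO3 in AcOH oxidises 21 to the ketone F3, and NaBH4 reduces it to the benzylic alcohol F4. Ketone 13 with LDA and TMSCl gives the silyl enol ether F5. TMSOTf (10 mol %) in CH2Cl2 at −78 °C joins F4 and F5 by SN1 benzylic alkylation to the C7–C3′ linked ketone F6, as a mixture at C7 and C3′. MsOH in CH2Cl2 then closes C14 onto the C2′ carbonyl by Friedel–Crafts cyclodehydration, with loss of the ketal on work-up, giving the keto indene F7. The conditions of step 4 restore the dioxolane.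

**Further compounds**

F1 | step 19 | bromohydrin of 26 (Br on C3′ syn to the cyclopropane, OH on C2′ anti) | CC1(CC[C@@H](C(C)C)[C@H]2[C@@H]3CC[C@@]4(Br)[C@H]6C[C@H]7C(C)(C)CCC[C@]7(C)c8c(OC)c(OC)c(C(C)C)c(c86)[C@]4(O)[C@@H]32)OCCO1
F2 | step 20 | cis-diol of 26 (both hydroxyls anti to the cyclopropane) | CC1(CC[C@@H](C(C)C)[C@H]2[C@@H]3CC[C@]4(O)[C@H]6C[C@H]7C(C)(C)CCC[C@]7(C)c8c(OC)c(OC)c(C(C)C)c(c86)[C@]4(O)[C@@H]32)OCCO1
F3 | step 18 | 11,12-dimethoxyabieta-8,11,13-trien-7-one | CC(C)c1cc2c(c(OC)c1OC)[C@@]1(C)CCCC(C)(C)[C@@H]1CC2=O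
F4 | step 18 | 11,12-dimethoxyabieta-8,11,13-trien-7β-ol | CC(C)c1cc2c(c(OC)c1OC)[C@@]1(C)CCCC(C)(C)[C@@H]1C[C@@H]2O
F5 | step 18 | trimethylsilyl enol ether of 13 | CC1(CC[C@@H](C(C)C)[C@H]2[C@@H]3CCC=C(O[Si](C)(C)C)[C@@H]32)OCCO1
F6 | step 18 | 3′-(11,12-dimethoxyabieta-8,11,13-trien-7-yl) derivative of 13 (C7 and C3′ epimers) | CC1(CC[C@@H](C(C)C)[C@H]2[C@@H]3CCC(C(=O)[C@@H]32)C2C[C@H]3C(C)(C)CCC[C@]3(C)c3c2cc(C(C)C)c(OC)c3OC)OCCO1
F7 | step 18 | fused indene with free methyl ketone | CC(=O)CC[C@@H](C(C)C)[C@H]1[C@@H]2CCC3=C([C@@H]21)c1c(C(C)C)c(OC)c(OC)c2c1[C@@H]3C[C@H]1C(C)(C)CCC[C@]21C
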